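Retrosynthetic overview
1. Late steps adjust only ring A. The axial C3 acetate comes from a C3 ketone by equatorial hydride delivery, and the equatorial C18 methyl comes from α-face methylation of the C3/C19 β-keto ester.
2. Key disconnection: the ring fusion bond C5–C10 is cut together with C3–C4. This opens both rings to the acyclic acid 18.
3. Enabling feature in ring A: C4 carries the C19 ester and lies between the ring fusion CH (C5) and the oxygenated C3. C5 is therefore the β-carbon of a C19 enoate and C3 is the aldol partner of its enolate. C10, at the other end of the bond, is a methyl-bearing quaternary carbon, so it can be made as a tertiary radical released from a sacrificial CO2H without touching C8=C17 or C13=C14.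
4. Order of ring formation: ring B closes first (C10 radical to C5), then ring A (C4 enolate to C3), both in one flask. C9, set by catalysis, is the only stereocentre of 18 that matters. It relays to C5 and C10, and these then direct C4 and C3.
5. Sources of 18: geraniol (C9, C11–C16), phosphonoacetate (C10 and the CO2H), an alkenylboronate (C5–C8, C17), 3-bromo-1,1-dimethoxypropane (C1–C3), MeI (C20) and methyl acrylate (C4, C19).

Key step: step 13

Remark: labdane numbering is used throughout. C1–C10 form the decalin and C11–C16 the side chain, with C16 the methyl on C13. C17 is the exocyclic methylene carbon, C18 the equatorial methyl on C4, C19 the ester carbon on C4, and C20 the methyl on C10. The SMILES is read as the normal labdane series with 5α-H, 9α-H, 10β-CH3, axial 4β-CO2CH3 and axial 3α-OAc, that is (3R,4R,5R,9S,10R).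

Step 1
Reactants: 1 geraniol
Product: 2 geranyl tert-butyldiphenylsilyl ether
Conditions: t-BuPh2SiCl (1.1 equiv), imidazole (2.2 equiv), CH2Cl2, 0 °C to rt
Reagents that add atoms: tert-butyl(chloro)diphenylsilane, CC(C)(C)[Si](Cl)(c1ccccc1)c1ccccc1
Why: Silyl ether protection of the primary allylic alcohol; the group should survive amide bases, Ru, light, hydride and mild acid and leaves with fluoride in the last step.

Step 2
Reactants: 2 geranyl tert-butyldiphenylsilyl ether
Product: 3 6,7-epoxygeranyl tert-butyldiphenylsilyl ether (racemic at the epoxide CH)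
Conditions: 3-chloroperbenzoic acid (1.0 equiv), CH2Cl2, −20 to 0 °C
Reagents that add atoms: 3-chloroperbenzoic acid, OOC(=O)c1cccc(Cl)c1
Why: Prilezhaev epoxidation should take the remote, more electron-rich trisubstituted alkene because the other one is deactivated by the allylic oxygen; the new stereocentre is racemic and is destroyed in step 3.

Step 3
Reactants: 3 6,7-epoxygeranyl tert-butyldiphenylsilyl ether
Product: 4 (4E)-6-[(tert-butyldiphenylsilyl)oxy]-4-methylhex-4-enal
Conditions: H5IO6 (1.2 equiv), THF/H2O, 0 °C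
Reagents that add atoms: none
Why: Periodic acid cleavage of the epoxide (Malaprade-type cleavage) should give the aldehyde, whose carbonyl carbon is the future C9, and leave the E alkene and the silyl ether untouched.

Step 4
Reactants: 4 (4E)-6-[(tert-butyldiphenylsilyl)oxy]-4-methylhex-4-enal; 5 triethyl phosphonoacetate
Product: 6 ethyl (2E,6E)-8-[(tert-butyldiphenylsilyl)oxy]-6-methylocta-2,6-dienoate
Conditions: LiCl (1.2 equiv), DBU (1.1 equiv), MeCN, rt
Reagents that add atoms: none
Why: Horner–Wadsworth–Emmons olefination under mild LiCl/amine conditions should give the E enoate without enolising the aldehyde.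

Step 5
Reactants: 7 2,3-dibromoprop-1-ene; 8 allylmagnesium bromide
Product: 9 2-bromohexa-1,5-diene
Conditions: Et2O, 0 °C to reflux
Reagents that add atoms: none
Why: Allylic substitution by the Grignard reagent takes place at the allylic C–Br bond only, since the vinylic bromide is inert.

Step 6
Reactants: 9 2-bromohexa-1,5-diene
Product: 10 2-(hexa-1,5-dien-2-yl)-4,4,5,5-tetramethyl-1,3,2-dioxaborolane
Conditions: bis(pinacolato)diboron (1.1 equiv), PdCl2(PPh3)2 (3 mol %), PPh3 (6 mol %), KOPh (1.5 equiv), toluene, 50 °C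
Reagents that add atoms: bis(pinacolato)diboron, CC1(C)OB(OC1(C)C)B1OC(C)(C)C(C)(C)O1
Why: Miyaura borylation of a 1-alkenyl bromide under the phenoxide conditions developed for this substrate class should leave the two alkenes in place.

Step 7
Reactants: 6 ethyl (2E,6E)-8-[(tert-butyldiphenylsilyl)oxy]-6-methylocta-2,6-dienoate; 10 2-(hexa-1,5-dien-2-yl)-4,4,5,5-tetramethyl-1,3,2-dioxaborolane
Product: 11 ethyl (3R,6E)-8-[(tert-butyldiphenylsilyl)oxy]-3-(hexa-1,5-dien-2-yl)-6-methyloct-6-enoate
Conditions: 10 (2.5 equiv), [Rh(OH)((S)-BINAP)]2 (3 mol % Rh), dioxane/H2O 10:1, 50 °C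
Reagents that add atoms: none
Why: Rhodium-catalysed asymmetric 1,4-addition (Hayashi–Miyaura reaction): the alkenylrhodium species bearing (S)-BINAP should bind the αsi face of the E enoate, insert and be hydrolysed, which sets C9 in the configuration of the target (R in 11).

Step 8
Reactants: 11 ethyl (3R,6E)-8-[(tert-butyldiphenylsilyl)oxy]-3-(hexa-1,5-dien-2-yl)-6-methyloct-6-enoate
Product: 12 (3R,6E)-8-[(tert-butyldiphenylsilyl)oxy]-3-(hexa-1,5-dien-2-yl)-6-methyloct-6-enoic acid
Conditions: LiOH (3 equiv), THF/MeOH/H2O, rt; 1 M HCl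
Reagents that add atoms: lithium hydroxide, [Li+].[OH-]
Why: Saponification of an unhindered ethyl ester; C9 is not acidic and is not touched.

Step 9
Reactants: 12 (3R,6E)-8-[(tert-butyldiphenylsilyl)oxy]-3-(hexa-1,5-dien-2-yl)-6-methyloct-6-enoic acid; 13 3-bromo-1,1-dimethoxypropane
Product: 14 (3R,6E)-8-[(tert-butyldiphenylsilyl)oxy]-2-(3,3-dimethoxypropyl)-3-(hexa-1,5-dien-2-yl)-6-methyloct-6-enoic acid (mixture at C2, the future C10)
Conditions: LiN(i-Pr)2 (2.2 equiv), THF, −78 to 0 °C; DMPU, 13 (1.3 equiv), 0 °C to rt; cold 1 M HCl to pH 4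
Reagents that add atoms: none
Why: Alkylation of the carboxylic acid dianion (enediolate) installs C1–C3 with C3 masked as an acetal; C10 forms as a mixture of epimers, which is irrelevant because C10 becomes planar in step 13.

Step 10
Reactants: 14 (3R,6E)-8-[(tert-butyldiphenylsilyl)oxy]-2-(3,3-dimethoxypropyl)-3-(hexa-1,5-dien-2-yl)-6-methyloct-6-enoic acid
Product: 15 (3S,6E)-8-[(tert-butyldiphenylsilyl)oxy]-2-(3,3-dimethoxypropyl)-3-(hexa-1,5-dien-2-yl)-2,6-dimethyloct-6-enoic acid (mixture at C2; same spatial arrangement at C3, the descriptor changes with the CIP ranking)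
Conditions: LiN(i-Pr)2 (2.5 equiv), THF, 0 to 40 °C; MeI (3 equiv), 0 °C; cold 1 M HCl to pH 4
Reagents that add atoms: iodomethane, CI
Why: A second enediolate alkylation builds the quaternary C10 and brings in C20; the smallest electrophile is used last because the centre is flanked by the branched C9, and the configuration at C10 again does not matter.

Step 11
Reactants: 15 (3S,6E)-8-[(tert-butyldiphenylsilyl)oxy]-2-(3,3-dimethoxypropyl)-3-(hexa-1,5-dien-2-yl)-2,6-dimethyloct-6-enoic acid; 16 methyl acrylate
Product: 17 (3S,6E)-8-[(tert-butyldiphenylsilyl)oxy]-2-(3,3-dimethoxypropyl)-3-[(5E)-7-methoxy-7-oxohepta-1,5-dien-2-yl]-2,6-dimethyloct-6-enoic acid (mixture at C2)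
Conditions: second-generation Hoveyda–Grubbs catalyst (3 mol %), 16 (5 equiv), CH2Cl2, 40 °C
Reagents that add atoms: none
Why: Olefin cross metathesis should engage only the monosubstituted alkene, since the 1,1-disubstituted and trisubstituted alkenes are much slower partners, and gives the E enoate that provides C4 and C19.

Step 12
Reactants: 17 (3S,6E)-8-[(tert-butyldiphenylsilyl)oxy]-2-(3,3-dimethoxypropyl)-3-[(5E)-7-methoxy-7-oxohepta-1,5-dien-2-yl]-2,6-dimethyloct-6-enoic acid
Product: 18 (3S,6E)-8-[(tert-butyldiphenylsilyl)oxy]-3-[(5E)-7-methoxy-7-oxohepta-1,5-dien-2-yl]-2,6-dimethyl-2-(3-oxopropyl)oct-6-enoic acid (mixture at C2)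
Conditions: AcOH/THF/H2O 3:1:1, 40 °C
Reagents that add atoms: water, O
Why: Mild acetal hydrolysis frees the C3 aldehyde; the acid is too weak to protonate the C8=C17 alkene, so lactonisation onto C8 should not occur, and too weak to cleave the silyl ether.

Step 13
Reactants: 18 (3S,6E)-8-[(tert-butyldiphenylsilyl)oxy]-3-[(5E)-7-methoxy-7-oxohepta-1,5-dien-2-yl]-2,6-dimethyl-2-(3-oxopropyl)oct-6-enoic acid
Product: 21 methyl 15-[(tert-butyldiphenylsilyl)oxy]-3-hydroxy-18-norlabda-8(17),13E-dien-19-oate (5α-H, 9α-H, 10β-CH3; mixture at C3 and C4), via tertiary C10 radical 19 (not isolated), via ring B ester enolate 20 (not isolated)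
Conditions: 4CzIPN (2,4,5,6-tetra(carbazol-9-yl)isophthalonitrile, 2 mol %), Cs2CO3 (1.1 equiv), degassed DMF (0.01 M), 450 nm LEDs, 25 °C
Reagents that add atoms: none
Why: Proposed new method: the excited photocatalyst oxidises the caesium carboxylate of 18, loss of CO2 gives the planar tertiary C10 radical 19 (both C10 epimers of 18 converge), 19 adds to C5 of the enoate, the resulting α-ester radical is reduced by the reduced photocatalyst to enolate 20 (radical–polar crossover), and 20 adds to the C3 aldehyde faster than it is protonated, the alkoxide then taking its proton from hydrogencarbonate. The closest known reaction types are the photoredox decarboxylative Giese addition of tertiary carboxylic acids, decarboxylative radical addition–polar cyclisation cascades, and radical conjugate addition–aldol bicyclisations started by hydrogen atom transfer to an alkene or by alkoxy radical scission; what has not been shown is their union on an acyclic acid that bears an enoate acceptor and an aldehyde terminator. Ring B closes in the 6-exo-trig mode (C5–C10) and ring A in the 6-(enolexo)-exo-trig mode (C3–C4). C5 and C10 are controlled by C9 through a chair-like transition state in which H9 lies close to the plane of the radical, the C11 chain and the enoate arm are pseudo-equatorial, and the C20 methyl rather than the CH2CH2CHO arm takes the pseudo-axial site, because an axial two-carbon arm flanked by two equatorial neighbours cannot escape a syn-pentane contact; this places C1 and C4 both equatorial on ring B and leads to the trans ring fusion. C3 and C4 are formed as mixtures and need no control, since C3 is oxidised in step 14 and C4 is reset in step 15. The step needs chemoselective radical generation beside three alkenes and 6-exo attack on C4=C5 in preference to attack on C13=C14 or C8=C17; the first is secured because the radical comes from the carboxylate and not from an alkene, the second by the polarity match between the nucleophilic tertiary radical and the only electron-poor alkene.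

Step 14
Reactants: 21 methyl 15-[(tert-butyldiphenylsilyl)oxy]-3-hydroxy-18-norlabda-8(17),13E-dien-19-oate
Product: 22 methyl 15-[(tert-butyldiphenylsilyl)oxy]-3-oxo-18-norlabda-8(17),13E-dien-19-oate (keto–enol mixture, C4 labile)
Conditions: Dess–Martin periodinane (1.3 equiv), CH2Cl2, 0 °C to rt
Reagents that add atoms: none
Why: Dess–Martin oxidation of the only free alcohol funnels all C3/C4 isomers of 21 into one β-keto ester.

Step 15
Reactants: 22 methyl 15-[(tert-butyldiphenylsilyl)oxy]-3-oxo-18-norlabda-8(17),13E-dien-19-oate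
Product: 23 methyl 15-[(tert-butyldiphenylsilyl)oxy]-3-oxolabda-8(17),13E-dien-19-oate (4α-CH3 equatorial, 4β-CO2CH3 axial)
Conditions: K2CO3 (2 equiv), MeI (3 equiv), acetone, 40 °C
Reagents that add atoms: iodomethane, CI
Why: C-alkylation of the β-keto ester enolate: the β face of C4 is blocked by the syn-axial C20 methyl on C10, so MeI should enter from the α face, which makes C18 equatorial and leaves the C19 ester axial.

Step 16
Reactants: 23 methyl 15-[(tert-butyldiphenylsilyl)oxy]-3-oxolabda-8(17),13E-dien-19-oate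
Product: 24 methyl 15-[(tert-butyldiphenylsilyl)oxy]-3α-hydroxylabda-8(17),13E-dien-19-oate
Conditions: LiBH(s-Bu)3 (1.5 equiv), THF, −78 °C; H2O
Reagents that add atoms: none
Why: Ketone reduction with a bulky trialkylborohydride: the reagent avoids the axial hydrogens at C1 and C5 on the α face and should attack along the equatorial trajectory, as it does with 4,4-disubstituted 3-oxo terpenoids, to give the axial 3α-alcohol; the hindered axial ester is not reduced.

Step 17
Reactants: 24 methyl 15-[(tert-butyldiphenylsilyl)oxy]-3α-hydroxylabda-8(17),13E-dien-19-oate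
Product: 25 methyl 3α-acetoxy-15-[(tert-butyldiphenylsilyl)oxy]labda-8(17),13E-dien-19-oate
Conditions: Ac2O (5 equiv), DMAP (0.2 equiv), pyridine, 50 °C
Reagents that add atoms: acetic anhydride, CC(=O)OC(C)=O
Why: DMAP-catalysed acetylation of the hindered axial alcohol proceeds with retention at C3.

Step 18
Reactants: 25 methyl 3α-acetoxy-15-[(tert-butyldiphenylsilyl)oxy]labda-8(17),13E-dien-19-oate
Product: 26 methyl 3α-acetoxy-15-hydroxylabda-8(17),13E-dien-19-oate (target)
Conditions: Bu4NF/AcOH 1:1 (2 equiv), THF, 0 °C to rt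
Reagents that add atoms: none
Why: Fluoride desilylation, buffered with acetic acid so that the acetate and the methyl ester are not attacked, frees the primary allylic alcohol.

Compound list
1 | geraniol | CC(C)=CCC/C(C)=C/CO | starting material
2 | geranyl tert-butyldiphenylsilyl ether | CC(C)=CCC/C(C)=C/CO[Si](c1ccccc1)(c1ccccc1)C(C)(C)C | intermediate
3 | 6,7-epoxygeranyl tert-butyldiphenylsilyl ether (racemic epoxide) | CC1(C)OC1CC/C(C)=C/CO[Si](c1ccccc1)(c1ccccc1)C(C)(C)C | intermediate
4 | (4E)-6-[(tert-butyldiphenylsilyl)oxy]-4-methylhex-4-enal | O=CCC/C(C)=C/CO[Si](c1ccccc1)(c1ccccc1)C(C)(C)C | intermediate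
5 | triethyl phosphonoacetate | CCOC(=O)CP(=O)(OCC)OCC | starting material
6 | ethyl (2E,6E)-8-[(tert-butyldiphenylsilyl)oxy]-6-methylocta-2,6-dienoate | CCOC(=O)/C=C/CC/C(C)=C/CO[Si](c1ccccc1)(c1ccccc1)C(C)(C)C | intermediate
7 | 2,3-dibromoprop-1-ene | C=C(Br)CBr | starting material
8 | allylmagnesium bromide | C=CC[Mg]Br | starting material
9 | 2-bromohexa-1,5-diene | C=CCCC(Br)=C | intermediate
10 | 2-(hexa-1,5-dien-2-yl)-4,4,5,5-tetramethyl-1,3,2-dioxaborolane | C=CCCC(=C)B1OC(C)(C)C(C)(C)O1 | intermediate
11 | ethyl (3R,6E)-8-[(tert-butyldiphenylsilyl)oxy]-3-(hexa-1,5-dien-2-yl)-6-methyloct-6-enoate | CCOC(=O)C[C@@H](CC/C(C)=C/CO[Si](c1ccccc1)(c1ccccc1)C(C)(C)C)C(=C)CCC=C | intermediate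
12 | (3R,6E)-8-[(tert-butyldiphenylsilyl)oxy]-3-(hexa-1,5-dien-2-yl)-6-methyloct-6-enoic acid | OC(=O)C[C@@H](CC/C(C)=C/CO[Si](c1ccccc1)(c1ccccc1)C(C)(C)C)C(=C)CCC=C | intermediate
13 | 3-bromo-1,1-dimethoxypropane | COC(CCBr)OC | starting material
14 | (3R,6E)-8-[(tert-butyldiphenylsilyl)oxy]-2-(3,3-dimethoxypropyl)-3-(hexa-1,5-dien-2-yl)-6-methyloct-6-enoic acid (mixture at C2) | OC(=O)C(CCC(OC)OC)[C@@H](CC/C(C)=C/CO[Si](c1ccccc1)(c1ccccc1)C(C)(C)C)C(=C)CCC=C | intermediate
15 | (3S,6E)-8-[(tert-butyldiphenylsilyl)oxy]-2-(3,3-dimethoxypropyl)-3-(hexa-1,5-dien-2-yl)-2,6-dimethyloct-6-enoic acid (mixture at C2) | OC(=O)C(C)(CCC(OC)OC)[C@@H](CC/C(C)=C/CO[Si](c1ccccc1)(c1ccccc1)C(C)(C)C)C(=C)CCC=C | intermediate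
16 | methyl acrylate | C=CC(=O)OC | starting material
17 | (3S,6E)-8-[(tert-butyldiphenylsilyl)oxy]-2-(3,3-dimethoxypropyl)-3-[(5E)-7-methoxy-7-oxohepta-1,5-dien-2-yl]-2,6-dimethyloct-6-enoic acid (mixture at C2) | OC(=O)C(C)(CCC(OC)OC)[C@@H](CC/C(C)=C/CO[Si](c1ccccc1)(c1ccccc1)C(C)(C)C)C(=C)CC/C=C/C(=O)OC | intermediate
18 | (3S,6E)-8-[(tert-butyldiphenylsilyl)oxy]-3-[(5E)-7-methoxy-7-oxohepta-1,5-dien-2-yl]-2,6-dimethyl-2-(3-oxopropyl)oct-6-enoic acid (mixture at C2) | OC(=O)C(C)(CCC=O)[C@@H](CC/C(C)=C/CO[Si](c1ccccc1)(c1ccccc1)C(C)(C)C)C(=C)CC/C=C/C(=O)OC | intermediate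
19 | tertiary C10 radical formed from 18 by loss of CO2 | C[C](CCC=O)[C@@H](CC/C(C)=C/CO[Si](c1ccccc1)(c1ccccc1)C(C)(C)C)C(=C)CC/C=C/C(=O)OC | intermediate
20 | ring B ester enolate (caesium salt; C5–C10 formed, ring A still open) | C=C1CC[C@@H](C=C([O-])OC)[C@](C)(CCC=O)[C@H]1CC/C(C)=C/CO[Si](c3ccccc3)(c3ccccc3)C(C)(C)C.[Cs+] | intermediate
21 | methyl 15-[(tert-butyldiphenylsilyl)oxy]-3-hydroxy-18-norlabda-8(17),13E-dien-19-oate (mixture at C3 and C4) | C=C1CC[C@@H]2[C@](C)(CCC(O)C2C(=O)OC)[C@H]1CC/C(C)=C/CO[Si](c3ccccc3)(c3ccccc3)C(C)(C)C | intermediate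
22 | methyl 15-[(tert-butyldiphenylsilyl)oxy]-3-oxo-18-norlabda-8(17),13E-dien-19-oate (C4 labile) | C=C1CC[C@@H]2[C@](C)(CCC(=O)C2C(=O)OC)[C@H]1CC/C(C)=C/CO[Si](c3ccccc3)(c3ccccc3)C(C)(C)C | intermediate
23 | methyl 15-[(tert-butyldiphenylsilyl)oxy]-3-oxolabda-8(17),13E-dien-19-oate | C=C1CC[C@@H]2[C@](C)(CCC(=O)[C@]2(C)C(=O)OC)[C@H]1CC/C(C)=C/CO[Si](c3ccccc3)(c3ccccc3)C(C)(C)C | intermediate
24 | methyl 15-[(tert-butyldiphenylsilyl)oxy]-3α-hydroxylabda-8(17),13E-dien-19-oate | C=C1CC[C@@H]2[C@](C)(CC[C@@H](O)[C@]2(C)C(=O)OC)[C@H]1CC/C(C)=C/CO[Si](c3ccccc3)(c3ccccc3)C(C)(C)C | intermediate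
25 | methyl 3α-acetoxy-15-[(tert-butyldiphenylsilyl)oxy]labda-8(17),13E-dien-19-oate | C=C1CC[C@@H]2[C@](C)(CC[C@@H](OC(C)=O)[C@]2(C)C(=O)OC)[C@H]1CC/C(C)=C/CO[Si](c3ccccc3)(c3ccccc3)C(C)(C)C | intermediate
26 | methyl 3α-acetoxy-15-hydroxylabda-8(17),13E-dien-19-oate | C=C1CC[C@@H]2[C@](C)(CC[C@@H](OC(C)=O)[C@]2(C)C(=O)OC)[C@H]1CC/C(C)=C/CO | target

Total step count: 18. Longest linear sequence: 16 (steps 1–4 and 7–18).

Steps most likely to fail

Step 13.
- What may go wrong: enolate 20 may be protonated before it reaches the aldehyde. The free aldehyde may condense under the basic conditions. The facial selectivity at C10 may be poor, which would erode the trans ring fusion.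
- Fallback (known chemistry only, sets out from 17 and returns at 21): the acetal acid 17 is cyclised by the established photoredox decarboxylative Giese reaction (4CzIPN, Cs2CO3, DMF/H2O, 450 nm), with water as proton source, to the ring B acetal ester F1. The C10 epimers can be separated at this stage. Deprotonation with LiN(i-Pr)2 at −78 °C and bromination with CBr4 gives the α-bromo ester F2. AcOH/THF/H2O then unmasks the bromo aldehyde F3. SmI2 in THF at −78 °C closes ring A by an intramolecular Reformatsky reaction to 21.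

Step 7.
- What may go wrong: protodeboronation of the α-substituted alkenylboronate, slow insertion into the β-alkyl enoate, or low enantioselectivity.
- Fallback (sets out from 6 and returns at 12): saponification of 6 gives the dienoic acid F4. Its mixed pivalic anhydride (t-BuCOCl, Et3N) reacts with lithiated 4-benzyl-1,3-oxazolidin-2-one (one enantiomer, of the sense that leads to 3R in F7) to give the N-enoyl imide F5. Bromide 9 and Mg give hexa-1,5-dien-2-ylmagnesium bromide F6. This is added with CuBr·SMe2 (THF/Me2S, −40 °C) to the chelated s-cis imide from the face opposite to the benzyl group and gives the adduct imide F7. LiOH/H2O2 cleaves the auxiliary and delivers 12.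

Step 16.
- What may go wrong: poor facial selectivity of hydride delivery next to the quaternary C4, which would give the equatorial alcohol.
- Fallback (sets out from 23 and returns at 25): NaBH4 in MeOH at 0 °C, which attacks axially from the α face, gives the equatorial 3β-alcohol F8. A Mitsunobu reaction (PPh3, diisopropyl azodicarboxylate, AcOH, toluene) then inverts C3 and gives the axial acetate 25 directly.

Further compounds
F1 | step 13 | methyl {(1S,2S,3S)-2-(3,3-dimethoxypropyl)-2-methyl-4-methylidene-3-[(3E)-5-(tert-butyldiphenylsilyloxy)-3-methylpent-3-enyl]cyclohexyl}acetate (ring B acetal ester; ring atoms 1, 2, 3 are C5, C10, C9) | C=C1CC[C@@H](CC(=O)OC)[C@](C)(CCC(OC)OC)[C@H]1CC/C(C)=C/CO[Si](c3ccccc3)(c3ccccc3)C(C)(C)C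
F2 | step 13 | α-bromo ester derived from F1 (Br on C4, mixture of epimers) | C=C1CC[C@@H](C(Br)C(=O)OC)[C@](C)(CCC(OC)OC)[C@H]1CC/C(C)=C/CO[Si](c3ccccc3)(c3ccccc3)C(C)(C)C
F3 | step 13 | bromo aldehyde derived from F2 (C3 aldehyde free) | C=C1CC[C@@H](C(Br)C(=O)OC)[C@](C)(CCC=O)[C@H]1CC/C(C)=C/CO[Si](c3ccccc3)(c3ccccc3)C(C)(C)C
F4 | step 7 | (2E,6E)-8-[(tert-butyldiphenylsilyl)oxy]-6-methylocta-2,6-dienoic acid | OC(=O)/C=C/CC/C(C)=C/CO[Si](c1ccccc1)(c1ccccc1)C(C)(C)C
F5 | step 7 | 4-benzyl-3-{(2E,6E)-8-[(tert-butyldiphenylsilyl)oxy]-6-methylocta-2,6-dienoyl}-1,3-oxazolidin-2-one (auxiliary drawn without its configuration here and in F7) | O=C(/C=C/CC/C(C)=C/CO[Si](c1ccccc1)(c1ccccc1)C(C)(C)C)N1C(Cc2ccccc2)COC1=O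
F6 | step 7 | hexa-1,5-dien-2-ylmagnesium bromide | C=CCCC(=C)[Mg]Br
F7 | step 7 | 4-benzyl-3-{(3R,6E)-8-[(tert-butyldiphenylsilyl)oxy]-3-(hexa-1,5-dien-2-yl)-6-methyloct-6-enoyl}-1,3-oxazolidin-2-one | O=C(C[C@@H](CC/C(C)=C/CO[Si](c1ccccc1)(c1ccccc1)C(C)(C)C)C(=C)CCC=C)N1C(Cc2ccccc2)COC1=O
F8 | step 16 | methyl 15-[(tert-butyldiphenylsilyl)oxy]-3β-hydroxylabda-8(17),13E-dien-19-oate | C=C1CC[C@@H]2[C@](C)(CC[C@H](O)[C@]2(C)C(=O)OC)[C@H]1CC/C(C)=C/CO[Si](c3ccccc3)(c3ccccc3)C(C)(C)C
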